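**Retrosynthetic overview**

- Target 20 comes from flavanone 19 by acidic removal of four MOM ethers, 19 from oxidation of the C4 carbinol 18, and 18 from desilylation of chroman 17.
- Ring C is the only ring built (rings A and B are bought as arenes): the O1–C8a bond is closed last by palladium-catalysed aryl etherification of the (S)-C2 carbinol onto the C8a triflate of 16.
- 16 comes from asymmetric transfer hydrogenation of aryl ketone 15, which comes from a silylated aldol (C3–C4 bond) between ring B methyl ketone 12 and ring A aldehyde triflate 10.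
- 10 comes from ortho-formylation and triflation of the symmetric phenol 7, made from phloroglucinol by mono-silylation, bis-MOM protection and directed lithiation–farnesylation between the two OMOM groups.
- Feature used: O1 of ring C bridges the benzylic stereocentre C2 and the aromatic carbon C8a of the phloroglucinol ring A. C8a already carries an oxygen that can become a triflate, so O1 can be supplied by a preformed (S)-carbinol whose C2–O bond is never broken. The C6 farnesyl lies between two equivalent oxygens (C5, C7), so the ring A phenol is symmetric and its formylation is unambiguous.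

Key step: step 11

Remark: the SMILES descriptor at C2 corresponds to (2S). Farnesyl means (2E,6E)-3,7,11-trimethyldodeca-2,6,10-trien-1-yl, MOM methoxymethyl, TIPS triisopropylsilyl, TBS tert-butyldimethylsilyl. Flavanone numbering (O1, C2–C4, C4a, C5–C8, C8a) is used throughout; phloroglucinol is used anhydrous.

**Route**

Step 1
Reactants: 1 phloroglucinol (benzene-1,3,5-triol)
Product: 2 5-(triisopropylsilyloxy)benzene-1,3-diol
Conditions: TIPSCl (1.0 equiv), imidazole, DMF, 0 °C → rt; chromatography
Reagents that add atoms: chlorotriisopropylsilane (TIPSCl), CC(C)[Si](Cl)(C(C)C)C(C)C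
Why: Statistical mono-O-silylation of the threefold symmetric triol with one equivalent of a bulky silyl chloride should give the monoether, separable from recovered 1 and the bis-ether, and it marks the one oxygen that later becomes the triflate leaving group.

Step 2
Reactants: 2 5-(triisopropylsilyloxy)benzene-1,3-diol
Product: 3 [3,5-bis(methoxymethoxy)phenoxy]triisopropylsilane
Conditions: MOMCl, i-Pr2NEt, CH2Cl2, 0 °C → rt
Reagents that add atoms: chloromethyl methyl ether (MOMCl), COCCl
Why: Williamson-type O-alkylation of the two remaining phenols with MOMCl and a hindered amine base installs the acetal groups that later direct lithiation, while the aryl TIPS ether is inert to these conditions.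

Step 3
Reactants: 3 [3,5-bis(methoxymethoxy)phenoxy]triisopropylsilane; 4 (2E,6E)-farnesyl bromide
Product: 6 {4-[(2E,6E)-farnesyl]-3,5-bis(methoxymethoxy)phenoxy}triisopropylsilane, via aryllithium 5 (not isolated)
Conditions: n-BuLi, THF, 0 °C; then 4, −78 °C → rt
Reagents that add atoms: none
Why: Directed ortho-metalation takes place at the only position flanked by two OMOM groups (cooperative coordination, while the bulky, weakly directing OTIPS shields its neighbours), and the aryllithium should displace the primary allylic bromide of 4 by SN2 with the (2E,6E) geometry untouched.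

Step 4
Reactants: 6 {4-[(2E,6E)-farnesyl]-3,5-bis(methoxymethoxy)phenoxy}triisopropylsilane
Product: 7 4-[(2E,6E)-farnesyl]-3,5-bis(methoxymethoxy)phenol
Conditions: Bu4NF, THF, 0 °C; aq NH4Cl work-up
Reagents that add atoms: none
Why: Fluoride attacks silicon and releases the phenoxide (silyl ether cleavage driven by the Si–F bond), leaving the MOM ethers and the triene untouched.

Step 5
Reactants: 7 4-[(2E,6E)-farnesyl]-3,5-bis(methoxymethoxy)phenol
Product: 9 3-[(2E,6E)-farnesyl]-6-hydroxy-2,4-bis(methoxymethoxy)benzaldehyde, via salicyl alcohol 8 (not isolated)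
Conditions: MgCl2, Et3N, (CH2O)n, MeCN, reflux; aq NH4Cl work-up
Reagents that add atoms: paraformaldehyde (formaldehyde), C=O
Why: Magnesium-mediated ortho-formylation (Casnati–Skattebøl): the magnesium phenoxide delivers formaldehyde to the ortho carbon and a second formaldehyde oxidises the salicyl alcohol 8 by hydride transfer, and since both ortho positions of the symmetric phenol are equivalent and the para position is blocked, one aldehyde should form.

Step 6
Reactants: 9 3-[(2E,6E)-farnesyl]-6-hydroxy-2,4-bis(methoxymethoxy)benzaldehyde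
Product: 10 2-formyl-3,5-bis(methoxymethoxy)-4-[(2E,6E)-farnesyl]phenyl trifluoromethanesulfonate
Conditions: PhNTf2, Et3N, DMAP (cat.), CH2Cl2, rt
Reagents that add atoms: N-phenylbis(trifluoromethanesulfonimide) (PhNTf2), O=S(=O)(N(c1ccccc1)S(=O)(=O)C(F)(F)F)C(F)(F)F
Why: O-Sulfonylation of the phenoxide with the mild triflyl donor PhNTf2 converts the C8a oxygen into the leaving group without generating acid that could harm the MOM ethers or the triene.

Step 7
Reactants: 11 3,5-dihydroxyacetophenone
Product: 12 1-[3,5-bis(methoxymethoxy)phenyl]ethan-1-one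
Conditions: MOMCl, i-Pr2NEt, CH2Cl2, 0 °C → rt
Reagents that add atoms: chloromethyl methyl ether (MOMCl), COCCl
Why: Williamson-type MOM protection of both phenols gives a methyl ketone whose only acidic C–H bonds are those of the acetyl group.

Step 8
Reactants: 12 1-[3,5-bis(methoxymethoxy)phenyl]ethan-1-one; 10 2-formyl-3,5-bis(methoxymethoxy)-4-[(2E,6E)-farnesyl]phenyl trifluoromethanesulfonate
Product: 14 racemic 2-{1-hydroxy-3-oxo-3-[3,5-bis(methoxymethoxy)phenyl]propyl}-3,5-bis(methoxymethoxy)-4-[(2E,6E)-farnesyl]phenyl trifluoromethanesulfonate, via lithium enolate 13 (not isolated)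
Conditions: LiN(SiMe3)2, THF, −78 °C; then 10, −78 °C; AcOH quench at −78 °C
Reagents that add atoms: none
Why: Aldol addition of the kinetic lithium enolate 13 to the non-enolisable, triflate-activated aldehyde forms C3–C4 at −78 °C, and the cold acetic acid quench should prevent retro-aldol, dehydration and attack of the aldolate on the triflate; the new C4 carbinol is racemic, which is harmless because C4 ends as the ketone.

Step 9
Reactants: 14 racemic aldol (β-hydroxy ketone triflate)
Product: 15 racemic 2-{1-(tert-butyldimethylsilyloxy)-3-oxo-3-[3,5-bis(methoxymethoxy)phenyl]propyl}-3,5-bis(methoxymethoxy)-4-[(2E,6E)-farnesyl]phenyl trifluoromethanesulfonate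
Conditions: TBSCl, imidazole, DMAP (cat.), DMF, rt
Reagents that add atoms: tert-butyldimethylsilyl chloride (TBSCl), CC(C)(C)[Si](C)(C)Cl
Why: Silylation of the secondary benzylic alcohol with TBSCl/imidazole (chosen over a silyl triflate, which could attack aryl MOM ethers) masks the C4 oxygen for the reduction and the coupling.

Step 10
Reactants: 15 racemic β-silyloxy aryl ketone triflate
Product: 16 2-{(3S)-3-[3,5-bis(methoxymethoxy)phenyl]-1-(tert-butyldimethylsilyloxy)-3-hydroxypropyl}-3,5-bis(methoxymethoxy)-4-[(2E,6E)-farnesyl]phenyl trifluoromethanesulfonate (both epimers at the silyloxy carbon)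
Conditions: RuCl[(S,S)-TsDPEN](p-cymene) (2 mol%), HCO2H/Et3N (5:2), CH2Cl2, 30 °C
Reagents that add atoms: none
Why: Noyori asymmetric transfer hydrogenation of the aryl alkyl ketone: the (S,S)-TsDPEN ruthenium hydride delivers hydride to the face that gives the (S)-carbinol (same sense as acetophenone to (S)-1-phenylethanol) under reagent control, so each C4 epimer should give the (S) configuration at the future C2, and triflate, silyl ether, MOM ethers and alkenes are not reduced.

Step 11
Reactants: 16 (3S)-carbinol aryl triflate (both C4 epimers)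
Product: 17 (2S,4RS)-4-(tert-butyldimethylsilyloxy)-5,7-bis(methoxymethoxy)-2-[3,5-bis(methoxymethoxy)phenyl]-6-[(2E,6E)-farnesyl]chroman
Conditions: Pd2(dba)3 (2.5 mol%), 2-(di-tert-butylphosphino)-3,6-dimethoxy-2′,4′,6′-triisopropylbiphenyl (tBuBrettPhos, 6 mol%), K3PO4, toluene, 80 °C
Reagents that add atoms: none
Why: Zerovalent palladium carrying the bulky phosphine inserts into the C8a–OTf bond, phosphate-assisted exchange of triflate for the C2 alkoxide on divalent palladium gives a seven-membered oxapalladacycle, and C–O reductive elimination forms O1–C8a. The closest known reaction type is the palladium-catalysed intramolecular etherification of aryl halides and triflates with secondary alcohols (Buchwald–Hartwig C–O coupling). Ring C closes as a six-membered ring in a formally 6-exo mode at the sp2 carbon C8a, by contraction of the palladacycle. No stereocentre is created, and C2 keeps its (S) configuration because only the O–H bond of the carbinol is broken, never C2–O. The step needs C–O reductive elimination to outrun β-hydride elimination from the palladium alkoxide and base attack at the triflate sulfur, which the di-tert-butyl biaryl phosphine and the weak, insoluble phosphate base should secure. The C4 silyl ether keeps the second oxygen away from palladium and from the triflate and blocks retro-aldol cleavage or elimination to a chalcone, and both C4 epimers converge later at the ketone.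

Step 12
Reactants: 17 (2S,4RS)-4-silyloxychroman
Product: 18 (2S,4RS)-5,7-bis(methoxymethoxy)-2-[3,5-bis(methoxymethoxy)phenyl]-6-[(2E,6E)-farnesyl]chroman-4-ol
Conditions: Bu4NF, THF, rt; aq NH4Cl work-up
Reagents that add atoms: none
Why: Fluoride-induced cleavage of the secondary TBS ether; with no carbonyl in the molecule the basic fluoride cannot open ring C, so C2 is safe.

Step 13
Reactants: 18 (2S,4RS)-chroman-4-ol
Product: 19 (2S)-5,7-bis(methoxymethoxy)-2-[3,5-bis(methoxymethoxy)phenyl]-6-[(2E,6E)-farnesyl]chroman-4-one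
Conditions: Dess–Martin periodinane, pyridine, CH2Cl2, 0 °C → rt
Reagents that add atoms: none
Why: Dess–Martin oxidation of the benzylic secondary alcohol to the aryl ketone proceeds by ligand exchange at iodine and α-hydrogen removal under near-neutral buffered conditions, merges the two C4 epimers and leaves the alkenes, the acetals and C2 alone.

Step 14
Reactants: 19 (2S)-tetrakis-MOM flavanone
Product: 20 (2S)-5,7-dihydroxy-2-(3,5-dihydroxyphenyl)-6-[(2E,6E)-farnesyl]chroman-4-one (CNP0186816.1)
Conditions: HCl (3 M aq), MeOH, rt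
Reagents that add atoms: none
Why: Acid-catalysed solvolysis of the four aryl MOM acetals via methoxymethyl oxocarbenium ions trapped by methanol; dilute acid at room temperature is chosen because flavanones are configurationally stable to acid (ring opening at C2 needs base) and trisubstituted alkenes protonate only slowly under these conditions.

**Compound list**

1 | phloroglucinol | Oc1cc(O)cc(O)c1 | starting material
2 | 5-(triisopropylsilyloxy)benzene-1,3-diol | CC(C)[Si](Oc1cc(O)cc(O)c1)(C(C)C)C(C)C | intermediate
3 | [3,5-bis(methoxymethoxy)phenoxy]triisopropylsilane | COCOc1cc(OCOC)cc(O[Si](C(C)C)(C(C)C)C(C)C)c1 | intermediate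
4 | (2E,6E)-farnesyl bromide | CC(C)=CCC/C(C)=C/CC/C(C)=C/CBr | starting material
5 | [2,6-bis(methoxymethoxy)-4-(triisopropylsilyloxy)phenyl]lithium | [Li]c1c(OCOC)cc(O[Si](C(C)C)(C(C)C)C(C)C)cc1OCOC | intermediate (not isolated)
6 | {4-[(2E,6E)-farnesyl]-3,5-bis(methoxymethoxy)phenoxy}triisopropylsilane | CC(C)=CCC/C(C)=C/CC/C(C)=C/Cc1c(OCOC)cc(O[Si](C(C)C)(C(C)C)C(C)C)cc1OCOC | intermediate
7 | 4-[(2E,6E)-farnesyl]-3,5-bis(methoxymethoxy)phenol | CC(C)=CCC/C(C)=C/CC/C(C)=C/Cc1c(OCOC)cc(O)cc1OCOC | intermediate
8 | 4-[(2E,6E)-farnesyl]-2-(hydroxymethyl)-3,5-bis(methoxymethoxy)phenol (as its magnesium phenoxide) | CC(C)=CCC/C(C)=C/CC/C(C)=C/Cc1c(OCOC)cc(O)c(CO)c1OCOC | intermediate (not isolated)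
9 | 3-[(2E,6E)-farnesyl]-6-hydroxy-2,4-bis(methoxymethoxy)benzaldehyde | CC(C)=CCC/C(C)=C/CC/C(C)=C/Cc1c(OCOC)cc(O)c(C=O)c1OCOC | intermediate
10 | 2-formyl-3,5-bis(methoxymethoxy)-4-[(2E,6E)-farnesyl]phenyl trifluoromethanesulfonate | CC(C)=CCC/C(C)=C/CC/C(C)=C/Cc1c(OCOC)cc(OS(=O)(=O)C(F)(F)F)c(C=O)c1OCOC | intermediate
11 | 3,5-dihydroxyacetophenone | CC(=O)c1cc(O)cc(O)c1 | starting material
12 | 1-[3,5-bis(methoxymethoxy)phenyl]ethan-1-one | CC(=O)c1cc(OCOC)cc(OCOC)c1 | intermediate
13 | lithium 1-[3,5-bis(methoxymethoxy)phenyl]ethen-1-olate | [Li]OC(=C)c1cc(OCOC)cc(OCOC)c1 | intermediate (not isolated)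
14 | racemic 2-{1-hydroxy-3-oxo-3-[3,5-bis(methoxymethoxy)phenyl]propyl}-3,5-bis(methoxymethoxy)-4-[(2E,6E)-farnesyl]phenyl trifluoromethanesulfonate | CC(C)=CCC/C(C)=C/CC/C(C)=C/Cc1c(OCOC)cc(OS(=O)(=O)C(F)(F)F)c(c1OCOC)C(O)CC(=O)c1cc(OCOC)cc(OCOC)c1 | intermediate
15 | racemic 2-{1-(tert-butyldimethylsilyloxy)-3-oxo-3-[3,5-bis(methoxymethoxy)phenyl]propyl}-3,5-bis(methoxymethoxy)-4-[(2E,6E)-farnesyl]phenyl trifluoromethanesulfonate | CC(C)=CCC/C(C)=C/CC/C(C)=C/Cc1c(OCOC)cc(OS(=O)(=O)C(F)(F)F)c(c1OCOC)C(O[Si](C)(C)C(C)(C)C)CC(=O)c1cc(OCOC)cc(OCOC)c1 | intermediate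
16 | 2-{(3S)-3-[3,5-bis(methoxymethoxy)phenyl]-1-(tert-butyldimethylsilyloxy)-3-hydroxypropyl}-3,5-bis(methoxymethoxy)-4-[(2E,6E)-farnesyl]phenyl trifluoromethanesulfonate, both epimers at the silyloxy carbon | CC(C)=CCC/C(C)=C/CC/C(C)=C/Cc1c(OCOC)cc(OS(=O)(=O)C(F)(F)F)c(c1OCOC)C(O[Si](C)(C)C(C)(C)C)C[C@@H](c1cc(OCOC)cc(OCOC)c1)O | intermediate
17 | (2S,4RS)-4-(tert-butyldimethylsilyloxy)-5,7-bis(methoxymethoxy)-2-[3,5-bis(methoxymethoxy)phenyl]-6-[(2E,6E)-farnesyl]chroman | CC(C)=CCC/C(C)=C/CC/C(C)=C/Cc1c(OCOC)cc2c(c1OCOC)C(O[Si](C)(C)C(C)(C)C)C[C@@H](c1cc(OCOC)cc(OCOC)c1)O2 | intermediate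
18 | (2S,4RS)-5,7-bis(methoxymethoxy)-2-[3,5-bis(methoxymethoxy)phenyl]-6-[(2E,6E)-farnesyl]chroman-4-ol | CC(C)=CCC/C(C)=C/CC/C(C)=C/Cc1c(OCOC)cc2c(c1OCOC)C(O)C[C@@H](c1cc(OCOC)cc(OCOC)c1)O2 | intermediate
19 | (2S)-5,7-bis(methoxymethoxy)-2-[3,5-bis(methoxymethoxy)phenyl]-6-[(2E,6E)-farnesyl]chroman-4-one | CC(C)=CCC/C(C)=C/CC/C(C)=C/Cc1c(OCOC)cc2c(c1OCOC)C(=O)C[C@@H](c1cc(OCOC)cc(OCOC)c1)O2 | intermediate
20 | (2S)-5,7-dihydroxy-2-(3,5-dihydroxyphenyl)-6-[(2E,6E)-farnesyl]chroman-4-one | CC(C)=CCC/C(C)=C/CC/C(C)=C/Cc1c(O)cc2c(c1O)C(=O)C[C@@H](c1cc(O)cc(O)c1)O2 | target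

**Step count**

Total: 14 steps. Longest linear sequence: 13 steps (steps 1–6, then 8–14); step 7 is the one-step side branch for ring B.

**Steps most likely to fail**

1. Step 11 (aryl ether closure). β-Hydride elimination from the palladium alkoxide, followed by hydrodetriflation, may outrun C–O reductive elimination; base cleavage of the triflate S–O bond is the second loss pathway. The fallback forms the other C–O bond of O1 by SN2 with inversion. It sets out from 15: transfer hydrogenation with RuCl[(R,R)-TsDPEN](p-cymene) and HCO2H/Et3N should give the (3R)-carbinol aryl triflate F1. Et4NOH (aq) in 1,4-dioxane at rt should then cleave the triflate to the (3R)-carbinol phenol F2. Mitsunobu cyclisation (PPh3, DIAD, THF, 0 °C) lets the phenol oxygen displace the activated carbinol oxygen at C2 with inversion. Ring B has only meta oxygens and does not stabilise a benzylic cation, so the displacement should stay SN2, and the route is rejoined at 17.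

2. Step 8 (aldol). The lithium aldolate sits six atoms from the triflate sulfur, so triflyl transfer to the alkoxide, retro-aldol cleavage or dehydration may compete if the mixture warms. The fallback avoids any free alkoxide by a Lewis-acid Mukaiyama aldol. It sets out from 12: LiN(SiMe3)2 then Me3SiCl in THF at −78 °C should give the trimethylsilyl enol ether F3. BF3·OEt2 in CH2Cl2 at −78 °C with aldehyde 10, followed by aq NaHCO3 work-up, should return the β-hydroxy ketone, rejoining the route at 14.

3. Step 14 (global MOM removal). Protonation of the trisubstituted alkenes of the farnesyl chain may lead to cyclisation onto the C5 or C7 phenol or to methanol addition, and prolonged acid exposure may open ring C and erode C2. The fallback replaces Brønsted-acid solvolysis by silyl transacetalisation. It sets out from 19: Me3SiOTf with 2,2′-bipyridyl in CH2Cl2 at 0 °C → rt should convert each aryl MOM ether into an aryl silyl ether, giving the tetrakis(trimethylsilyl) ether of the flavanone F4. Hydrolysis with pH 7 buffer in THF should then release the phenols, arriving at 20.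

**Further compounds**

F1 | step 11 | 2-{(3R)-3-[3,5-bis(methoxymethoxy)phenyl]-1-(tert-butyldimethylsilyloxy)-3-hydroxypropyl}-3,5-bis(methoxymethoxy)-4-[(2E,6E)-farnesyl]phenyl trifluoromethanesulfonate | CC(C)=CCC/C(C)=C/CC/C(C)=C/Cc1c(OCOC)cc(OS(=O)(=O)C(F)(F)F)c(c1OCOC)C(O[Si](C)(C)C(C)(C)C)C[C@H](c1cc(OCOC)cc(OCOC)c1)O
F2 | step 11 | 2-{(3R)-3-[3,5-bis(methoxymethoxy)phenyl]-1-(tert-butyldimethylsilyloxy)-3-hydroxypropyl}-3,5-bis(methoxymethoxy)-4-[(2E,6E)-farnesyl]phenol | CC(C)=CCC/C(C)=C/CC/C(C)=C/Cc1c(OCOC)cc(O)c(c1OCOC)C(O[Si](C)(C)C(C)(C)C)C[C@H](c1cc(OCOC)cc(OCOC)c1)O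
F3 | step 8 | {1-[3,5-bis(methoxymethoxy)phenyl]ethenyloxy}trimethylsilane | C=C(O[Si](C)(C)C)c1cc(OCOC)cc(OCOC)c1
F4 | step 14 | (2S)-5,7-bis(trimethylsilyloxy)-2-[3,5-bis(trimethylsilyloxy)phenyl]-6-[(2E,6E)-farnesyl]chroman-4-one | CC(C)=CCC/C(C)=C/CC/C(C)=C/Cc1c(O[Si](C)(C)C)cc2c(c1O[Si](C)(C)C)C(=O)C[C@@H](c1cc(O[Si](C)(C)C)cc(O[Si](C)(C)C)c1)O2
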